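The target can fall back to starting material, so no length of waiting can pile it up without end.

    starting material + partner ⇌ target (K1 = 59 M⁻¹, k1 = 0.33 M⁻¹ min⁻¹)
    starting material + partner ⇌ isomer of the product (K2 = 120 M⁻¹, k2 = 0.17 M⁻¹ min⁻¹)
    starting material ⇌ dormant form (K3 = 2.2, k3 = 8.1 × 10⁻⁴ min⁻¹)
    gas ⇌ partner, rate k4*(csat - [partner]) (k4 = 0.065 min⁻¹, csat = 27 mM)

starting material 0.30 M (fed, over 2.5 h); gas 27 mM (held); time 10 d; the fed solution adds 1.0 times the starting volume

- charges are per starting volume, the dose included; the dosed solution carries all of it
- at the start none of partner is dissolved
- what has gone from starting material into another species counts as reacted, even if it can come back
- run time (flask): 10 d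

- part of the starting material gone at 10 d
- the target standing at 10 d, as a percentage of the starting material charged
- the isomer of the product standing at 10 d, as a percentage of the starting material charged
- amount of target if the flask were left three thousand times as long, in percent of the starting material charged

Turned round, the question is what the given numbers would have to say for the target to stand ahead of the isomer of the product at the asked time. At any moment the target forms 1.94 times as fast as the isomer, and because both come from the same pair of reactants, that ratio does not drift with the amounts. The drift lies in the way back: per unit of each, the target returns at 0.00559 min⁻¹ and the isomer at 0.00142 min⁻¹, so the two flows balance at 2.03 of isomer per target.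

A final lead for the target (kinetic rather than thermodynamic control) would therefore need a run short against the return times. The longest of these belongs to the dormant form, 1.89 d, yet the run lasts 5.29 such times.

Partner refills in about 15.4 min, so this reckoning holds it at saturation. Starting material then has weight 1, the dormant form 2.2, the target 1.59 and the isomer 3.24. The target's weight over their sum gives 19.8 % as the resting share of the target, a part of the charge into which the charge itself does not enter. The same sum puts the isomer at 40.3 % and the part gone at 87.6 %.

The forecast gives 87.6 % gone, 19.8 % of target, 40.3 % of isomer and 19.8 % of target after the far longer wait, holding the flask at the asked time to be “already essentially at equilibrium”.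

The simulated flask gives 87.5 % gone, 19.8 % of target, and 19.8 % of target after the far longer wait. The isomer of the product in that flask stands at 40.3 % at the asked time.

In this flask the half-lives of starting material by the forward passing into the isomer alone, 0.16 d at 0.0880 d, and into the dormant form alone, 0.59 d at that time, are both shorter than the 10 d run, and the target, 22.5 % at the end of the feed, stands at 19.8 % against the resting share of 19.8 %. The neighbour flask with 0.51 M of starting material, a charge absent from the resting share, ends with 19.8 % of target.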